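Target cannot come from substrate that is no longer there, so I first asked how much the noon flask still held.

| flask | substrate | coupling partner | free catalyst | remark | time |
|---|---|---|---|---|---|
| noon | 20 mM | 0.95 equiv | 0.53 mol% | the very flask that is asked about, followed so far |  |
| flask | 20 mM | 0.950 equiv | 0.53 mol% |  | 8.0 d |

noon run (percent of the substrate charged)

| time / d | target / % | substrate / % |
|---|---|---|
| 0.625 | 29.2 | 40.0 |
| 1.04 | 39.2 | 24.9 |
| 1.67 | 49.0 | 13.0 |
| 3.00 | 56.8 | 3.0 |
| 5.00 | 60.4 | 1.0 |
| 8.00 | 60.7 | 0.2 |

(standard deviation of a reading: 0.3 percentage points)

- Saturday's: at 8.0 d add free catalyst, 100% of the amount charged, then wait 2.5 d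
- Monday's: at 8.0 d add coupling partner, 50.0% of the amount charged, then wait 2.5 d
- Friday's: change nothing and wait 2.5 d more
- Tuesday's: at 8.0 d take out 90% of the target then present, then wait 2.5 d

- target that was removed still counts
- what was read earlier has a scatter of 0.3 percentage points, one standard deviation
- additions bring no volume worth counting

* target, in percent of the substrate first charged, at 8.0 d
* what to do for the largest gain in target; "none" if nothing gains more than 2 percentage points (Saturday's / Monday's / Friday's / Tuesday's / none)
* target present, with what was taken out counted in, in percent of the substrate first charged, after Friday's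
* target present, with what was taken out counted in, in percent of the substrate first charged, after Tuesday's

At 8.00 d, c(substrate) read 0.200% of the charge, and I called this the reserve, the most new target this flask can still draw from substrate. Even with two scatters added, 0.800%, it lay below the margin of 2 percentage points. Counting one coupling partner per target, 36.1% of its charge remained, more than the share of substrate, so coupling partner was not the limiting reagent in this flask. Target rose by 0.3 points between the last two readings, about one scatter. My own reckoning therefore put target at about 60.7% at 8.0 d, with a ceiling of 60.9%, and the answer "none".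

The forecast gave 60.7%, none, 60.8% after Friday's and 60.8% after Tuesday's, on the grounds that “Only the last 0.2% of substrate remains, so no option gains 2 points”.

The flask gave 60.4%, none, 60.4% and 60.5%, so the forecast held.

    substrate + free catalyst ⇌ catalyst intermediate A (K = 159 L mol⁻¹, k = 585 L mol⁻¹ h⁻¹)
    catalyst intermediate B → free catalyst + target (k = 26.0 h⁻¹)
    coupling partner + catalyst intermediate A ⇌ catalyst intermediate B (K = 36.3 L mol⁻¹, k = 1.09 × 10⁵ L mol⁻¹ h⁻¹)
    2 substrate → self-condensation product (k = 1.20 L mol⁻¹ h⁻¹)
    coupling partner → decomposition product (k = 1.56 × 10⁻⁴ h⁻¹)
    free catalyst + target → spent catalyst (k = 0.155 L mol⁻¹ h⁻¹)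

Tuesday's brought the largest gain, 0.054 points, which stayed below the reserve of 0.200%. The neighbour flask, charged with 8.0 mM of substrate at the same equivalents and loadings, held a reserve of 5.0% at 8.0 d, above the margin, so there the same reckoning did not exclude a gain. Its ceiling came to 58.1%, against 53.1% of target.

The earlier runs and the new flask were generated by integration with constants of no real substance; scatter was added.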